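## The problem

The target is the γ-lactone of an ω-oxygenated 2-alkylhomocitric acid. It has an oxolan-2-one ring (O1, C2, C3, C4, C5=O) whose C2 is fully substituted (ring O1, a carboxyl, ring C3 and the exocyclic methine C1'). C1' carries a second carboxyl and a ten-carbon chain that ends as the 1-O-ester of (R)-malic acid.

The core difficulty is the vicinal pair C2 (S, tetrasubstituted, oxygenated) and C1' (S, tertiary). It sits in an open, carboxyl-crowded array where neither centre easily directs the other, and C1' can epimerise whenever its carboxyl is at the aldehyde or activated-ester level. The malate centre is ten methylene groups away, cannot be controlled from the core and must come from the chiral pool. It has to be joined through its C1 carboxyl only, leaving its C4 carboxyl and hydroxyl free. The molecule ends with three free acids beside two esters (the lactone and the primary alkyl malate), so no late step may use hydroxide, alkoxide or hydride. The secondary malate hydroxyl also excludes strong oxidants once it is in place.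

The feature that opens the plan is a hidden six-membered ring. The carboxyl carbon on C1' and the lactone carbonyl C5 are the two ends of the six-carbon path C(O)–C1'–C2–C3–C4–C5. Joined as a C=C they give a cyclohexene in which C1' (alkyl) and C2 (O, CO2H) are adjacent ring atoms. That cyclohexene is the "ortho" Diels–Alder adduct of a 1-alkylbuta-1,3-diene and a 2-oxyacrylate. One cycloaddition can therefore set both stereocentres, and ozonolysis of the ring alkene then releases the chain carboxyl and the lactone carbonyl together.

## Retrosynthesis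

**22 ⇒ 21 ⇒ 20.** The lactone bond O1–C5 is cut to the open hydroxy tetra-acid 21. Its tertiary hydroxyl and C2 carboxyl are then tied up as the pivalaldehyde (7) acetal, the dioxolanone 20. Against methyl or benzyl esters, this mask needs no extra step because it arrives with the dienophile, and it falls to aqueous acid, the one reagent class the malate ester tolerates. The forward step must cleave a hindered acylal without hydrolysing a primary alkyl ester; the lactone then closes by itself.

**20 ⇒ 17.** The carboxyl carbon on C1' and the carboxyl carbon of the propanoic arm are reconnected as C7=C8 of the 1,3-dioxaspiro[4.5]dec-7-ene 17. Against carrying these carboxyls as esters, the alkene needs no deprotection and cannot epimerise C6. Three free acids shrink to one. The forward ozonolysis and oxidation must spare a secondary alcohol and a free acid.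

**17 ⇒ 13 + 15.** The malate ester C–O bond is cut. The acyl donor 15 is the O-acylated cyclic anhydride of (R)-malic acid 14 and is known to open at the carbonyl next to the oxygenated carbon. Doing this before the ring is cleaved means the primary hydroxyl of 13 is the only nucleophile and no core acid exists yet, so no protecting group is needed on either partner. The forward step must be regioselective for C1 of the anhydride.

**13 ⇒ 12.** Only the silyl ether is changed; it is needed for the carbanion step and the thermal step.

**12 ⇒ 11 + 10 (key).** Ring bonds C5–C6 and C9–C10 are cut in a retro-Diels–Alder sense. This gives the achiral (E)-diene 11 and the chiral methylidene dioxolanone 10. Against an aldol cut of the same C–C bond, both stereocentres come from one transition state on a rigid dienophile. The precursors carry one stereocentre (the acetal carbon of 10) against three in 12. The forward reaction must be "ortho"-regioselective, carbonyl-exo and anti to the tert-butyl group.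

**11 ⇒ 5 ⇒ 4 + 3.** The diene is masked as its cheletropic adduct 5, which is cut between sulfolene C2 and the decyl chain into 3-sulfolene 4 and iodide 3. Against a Wittig route, thermal unmasking gives the (E)-diene only; against alkyne routes it is shorter. The alkylation must outrun ring opening of the sulfolenyl anion.

**10 ⇒ 9 ⇒ 8 ⇒ 6 + 7.** The exocyclic alkene is traced through bromide 9 to the cis acetal 8 of (R)-lactic acid 6 and pivalaldehyde 7. The lactate centre is used only to set the acetal carbon and is then erased.

**3 ⇒ 2 ⇒ 1 and 15 ⇒ 14.** These are functional-group changes on commercial 10-bromodecan-1-ol 1 and (R)-malic acid 14.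

## Roads not taken

**Alternative 1:** the most obvious cut is the C2–C1' bond as an aldol, joining an enolate equivalent of the 12-oxygenated dodecanoyl chain to a 2-oxoglutarate diester. The forward key step is a chiral-Lewis-acid or auxiliary-controlled aldol addition giving the tertiary aldol A1.
- Two independent selectivities are needed: face selection at a ketone whose two substituents are both ester-bearing chains, and enolate geometry of a long-chain ester. In the chosen plan both centres follow from one cycloaddition geometry.
- A1 is a tertiary β-hydroxy ester with an epimerisable α-methine. Freeing its three esters needs base, which invites retro-aldol and epimerisation, and forces the malate to be attached last onto a free hydroxy diacid.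
- It is no shorter. A catalytic form of this cut is kept only as the fallback for step 7.

**Alternative 2:** dearomatisation of a furan. The same bond is made by a vinylogous Mukaiyama–Michael addition of the 2-silyloxyfuran A2 to a β-formylacrylate ester under iminium catalysis, giving butenolide A3 with both centres.
- A3 holds only two of the ten chain carbons. The rest must be added by Wittig olefination with a C8 ω-oxygenated ylide, and two C=C bonds must then be hydrogenated.
- Its methyl and ethyl esters must be hydrolysed beside the lactone before the malate can be attached.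
- This is three to four operations after the key step that the Diels–Alder plan does not need, because the whole chain arrives with the diene.

**Alternative 3:** chiral-pool malate. Fráter–Seebach dianion alkylation of a dialkyl (S)-malate with iodide 3 gives the 3-alkylmalate A4. C2 is then quaternised by self-regeneration of stereocentres (pivalaldehyde acetal, enolate allylation, hydroboration and oxidation to the propanoic arm).
- The stereochemistry is mismatched. The anti-selective alkylation gives (2S,3R), but retentive quaternisation at C2 needs the (2S,3S) pairing, so a minor isomer or an epimerisation would have to be used.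
- It needs two strong-base steps. The second can deprotonate the ester-bearing methine and eliminate the acetal oxygen.
- The core alone costs about as many steps as the whole chosen route.

Key step: step 7

Remark: read from the SMILES, the centres are (S) at lactone C2, (S) at the chain methine and (R) in the malate, which is esterified through the carboxyl next to its carbinol; 1, 4, 6, 7 and 14 are taken as commercial.

## Route

Step 1
Reactants: 1 10-bromodecan-1-ol
Product: 2 [(10-bromodecyl)oxy](tert-butyl)dimethylsilane
Conditions: TBSCl, imidazole, DMF, 0 °C → rt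
Reagents that add atoms: tert-butyldimethylsilyl chloride (TBSCl), CC(C)(C)[Si](C)(C)Cl
Why: Standard silylation of a primary alcohol; the silyl ether protects the hydroxyl through the carbanion alkylation (step 3) and the thermal step 7.

Step 2
Reactants: 2 [(10-bromodecyl)oxy](tert-butyl)dimethylsilane
Product: 3 tert-butyl[(10-iododecyl)oxy]dimethylsilane
Conditions: NaI, acetone, reflux
Reagents that add atoms: sodium iodide, [Na+].[I-]
Why: Finkelstein exchange driven by precipitation of NaBr; the iodide is needed because the sulfolenyl anion of step 3 is short-lived.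

Step 3
Reactants: 4 3-sulfolene (2,5-dihydrothiophene 1,1-dioxide); 3 tert-butyl[(10-iododecyl)oxy]dimethylsilane
Product: 5 rac-2-{10-[(tert-butyldimethylsilyl)oxy]decyl}-2,5-dihydrothiophene 1,1-dioxide
Conditions: LiN(SiMe3)2 added to 4 + 3, THF/HMPA (4:1), −78 °C
Reagents that add atoms: none
Why: SN2 alkylation of the α-sulfonyl allyl carbanion with in situ trapping at −78 °C, which should outrun ring opening of the anion. The new centre is racemic and is destroyed in step 7.

Step 4
Reactants: 6 (R)-lactic acid; 7 pivalaldehyde
Product: 8 (2R,5R)-2-tert-butyl-5-methyl-1,3-dioxolan-4-one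
Conditions: TsOH·H2O (cat.), H2SO4 (cat.), pentane, reflux, Dean–Stark; recrystallise from pentane/Et2O at −78 °C
Reagents that add atoms: none
Why: Acid-catalysed acetalisation with water removal; the cis acetal is expected to be favoured, so the lactate centre fixes the acetal carbon as (2R). Crystallisation removes the trans isomer, which would lead to the enantiomeric dienophile.

Step 5
Reactants: 8 (2R,5R)-2-tert-butyl-5-methyl-1,3-dioxolan-4-one
Product: 9 (2S,5S)-5-bromo-2-tert-butyl-5-methyl-1,3-dioxolan-4-one
Conditions: NBS, AIBN (cat.), CCl4, reflux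
Reagents that add atoms: N-bromosuccinimide, O=C1CCC(=O)N1Br
Why: Wohl–Ziegler-type radical bromination at the captodative C5–H. Bromine should enter trans to tert-butyl, and this centre is erased in step 6.

Step 6
Reactants: 9 (2S,5S)-5-bromo-2-tert-butyl-5-methyl-1,3-dioxolan-4-one
Product: 10 (2R)-2-tert-butyl-5-methylidene-1,3-dioxolan-4-one
Conditions: Et3N, Et2O, 0 °C → rt
Reagents that add atoms: none
Why: E2 dehydrobromination to the exocyclic alkene; the acetal carbon C2 is untouched and is now the only stereocentre.

Step 7
Reactants: 5 rac-2-{10-[(tert-butyldimethylsilyl)oxy]decyl}-2,5-dihydrothiophene 1,1-dioxide; 10 (2R)-2-tert-butyl-5-methylidene-1,3-dioxolan-4-one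
Product: 12 (2R,5S,6R)-2-tert-butyl-6-{10-[(tert-butyldimethylsilyl)oxy]decyl}-1,3-dioxaspiro[4.5]dec-7-en-4-one, via (E)-diene 11 (not isolated)
Conditions: PhMe, NaHCO3, BHT (cat.), 115 °C, slow Ar sweep
Reagents that add atoms: none
Why: On heating, 5 loses its SO2 bridge by a thermally allowed, concerted cheletropic extrusion (disrotatory, alkyl group turning outward) that gives only the (E)-diene 11, which is trapped by the captodative exocyclic alkene of 10 in a concerted, asynchronous [4+2] cycloaddition. The closest known reaction types are thermal Diels–Alder reactions of 2-tert-butyl-5-methylidene-1,3-dioxolan-4-ones with acyclic 1-substituted dienes and the use of 2-alkyl-3-sulfolenes as in situ diene sources. The cyclohexene ring is closed in one intermolecular suprafacial/suprafacial [4π+2π] event that forms C5–C6 and C9–C10 of the spiro system; no separate cyclisation is involved. Regiochemistry follows the "ortho" rule: the unsubstituted diene terminus (larger HOMO coefficient) bonds to the β-CH2 of 10 (larger LUMO coefficient), so the spiro carbon becomes attached to the alkyl-bearing carbon. The spiro centre C5 is controlled by the C2 tert-butyl group of 10, which shields one face of the planar dioxolanone so that the diene adds anti to it and gives (5S). The methine C6 is controlled by transition-state topology: this s-cis-locked α-oxy lactone dienophile is expected to react with its carbonyl exo (ring oxygen endo), which places the (E)-alkyl group cis to O1 and gives (6R), the (S)-methine of the target. The step therefore needs ortho regioselectivity, carbonyl-exo selectivity and anti-tert-butyl facial selectivity; the first rests on the 1-alkyl group of the diene, the other two on the rigid acetal ring of 10. BHT suppresses radical polymerisation of 10, and NaHCO3 with the argon sweep removes the extruded gas.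

Step 8
Reactants: 12 (2R,5S,6R)-2-tert-butyl-6-{10-[(tert-butyldimethylsilyl)oxy]decyl}-1,3-dioxaspiro[4.5]dec-7-en-4-one
Product: 13 (2R,5S,6R)-2-tert-butyl-6-(10-hydroxydecyl)-1,3-dioxaspiro[4.5]dec-7-en-4-one
Conditions: HF·pyridine, pyridine/THF, 0 °C → rt
Reagents that add atoms: none
Why: Fluoride-mediated desilylation under buffered, non-nucleophilic conditions that should leave the acylal lactone and the alkene untouched.

Step 9
Reactants: 14 (R)-malic acid
Product: 15 (3R)-2,5-dioxooxolan-3-yl trifluoroacetate
Conditions: (CF3CO)2O, neat, 0 °C → rt; evaporate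
Reagents that add atoms: trifluoroacetic anhydride, O=C(OC(=O)C(F)(F)F)C(F)(F)F
Why: Dehydration to the cyclic anhydride with concurrent O-trifluoroacetylation; no bond to the stereocentre is broken, so (R) is retained.

Step 10
Reactants: 13 (2R,5S,6R)-2-tert-butyl-6-(10-hydroxydecyl)-1,3-dioxaspiro[4.5]dec-7-en-4-one; 15 (3R)-2,5-dioxooxolan-3-yl trifluoroacetate
Product: 17 (3R)-4-({10-[(2R,5S,6R)-2-tert-butyl-4-oxo-1,3-dioxaspiro[4.5]dec-7-en-6-yl]decyl}oxy)-3-hydroxy-4-oxobutanoic acid, via O-trifluoroacetyl half-ester 16 (not isolated)
Conditions: 15 (excess), CH2Cl2/THF, 0 °C → rt; then H2O/THF, NaHCO3 to pH 7, rt; acidify to pH 3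
Reagents that add atoms: none
Why: Regioselective alcoholysis of the cyclic anhydride at the carbonyl next to the electron-poor CH–OCOCF3 carbon gives the 1-ester with the C4 acid free; the labile trifluoroacetate is then solvolysed. The core acids are still masked, so the primary hydroxyl of 13 is the only nucleophile.

Step 11
Reactants: 17 (3R)-4-({10-[(2R,5S,6R)-2-tert-butyl-4-oxo-1,3-dioxaspiro[4.5]dec-7-en-6-yl]decyl}oxy)-3-hydroxy-4-oxobutanoic acid
Product: 20 (3R)-4-({(11S)-11-carboxy-11-[(2R,4S)-2-tert-butyl-4-(2-carboxyethyl)-5-oxo-1,3-dioxolan-4-yl]undecyl}oxy)-3-hydroxy-4-oxobutanoic acid, via ozonide 18 (not isolated), via dialdehyde 19 (not isolated)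
Conditions: O3, CH2Cl2, −78 °C (to first excess); Me2S, −78 °C → rt; concentrate; NaClO2, NaH2PO4, 2-methyl-2-butene, t-BuOH/H2O, 0 °C → rt
Reagents that add atoms: ozone, [O-][O+]=O; sodium chlorite, [Na+].[O-]Cl=O
Why: Criegee ozonolysis of the only C=C followed by Pinnick oxidation of both aldehydes at pH 3–4, conditions that spare the secondary hydroxyl, the acetal and the esters. Telescoping without base is meant to keep the α-methine of 19 intact.

Step 12
Reactants: 20 (3R)-4-({(11S)-11-carboxy-11-[(2R,4S)-2-tert-butyl-4-(2-carboxyethyl)-5-oxo-1,3-dioxolan-4-yl]undecyl}oxy)-3-hydroxy-4-oxobutanoic acid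
Product: 22 (2S)-2-[(1S)-1-carboxy-11-{[(2R)-3-carboxy-2-hydroxypropanoyl]oxy}undecyl]-5-oxooxolane-2-carboxylic acid, via hydroxy tetra-acid 21 (not isolated)
Conditions: TFA/H2O (9:1), rt → 40 °C; concentrate; reversed-phase chromatography
Reagents that add atoms: water, O (taken up in 21 and given back on lactonisation)
Why: Acid-catalysed hydrolysis of the acylal through its acyloxy-stabilised oxocarbenium ion should be faster than hydrolysis of the primary alkyl malate ester. The freed tertiary hydroxyl then closes the γ-lactone onto the propanoic arm (5-exo-trig); no stereocentre is touched.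

## Compound list

1 | 10-bromodecan-1-ol | OCCCCCCCCCCBr | starting material
2 | [(10-bromodecyl)oxy](tert-butyl)dimethylsilane | CC(C)(C)[Si](C)(C)OCCCCCCCCCCBr | intermediate
3 | tert-butyl[(10-iododecyl)oxy]dimethylsilane | CC(C)(C)[Si](C)(C)OCCCCCCCCCCI | intermediate
4 | 3-sulfolene (2,5-dihydrothiophene 1,1-dioxide) | O=S1(=O)CC=CC1 | starting material
5 | rac-2-{10-[(tert-butyldimethylsilyl)oxy]decyl}-2,5-dihydrothiophene 1,1-dioxide | CC(C)(C)[Si](C)(C)OCCCCCCCCCCC1C=CCS1(=O)=O | intermediate
6 | (R)-lactic acid | C[C@@H](O)C(=O)O | starting material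
7 | pivalaldehyde | CC(C)(C)C=O | starting material
8 | (2R,5R)-2-tert-butyl-5-methyl-1,3-dioxolan-4-one | C[C@H]1O[C@@H](C(C)(C)C)OC1=O | intermediate
9 | (2S,5S)-5-bromo-2-tert-butyl-5-methyl-1,3-dioxolan-4-one | C[C@@]1(Br)O[C@@H](C(C)(C)C)OC1=O | intermediate
10 | (2R)-2-tert-butyl-5-methylidene-1,3-dioxolan-4-one | C=C1O[C@@H](C(C)(C)C)OC1=O | intermediate
11 | tert-butyldimethyl{[(11E)-tetradeca-11,13-dien-1-yl]oxy}silane | CC(C)(C)[Si](C)(C)OCCCCCCCCCC/C=C/C=C | intermediate
12 | (2R,5S,6R)-2-tert-butyl-6-{10-[(tert-butyldimethylsilyl)oxy]decyl}-1,3-dioxaspiro[4.5]dec-7-en-4-one | CC(C)(C)[Si](C)(C)OCCCCCCCCCC[C@@H]1C=CCC[C@]12O[C@@H](C(C)(C)C)OC2=O | intermediate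
13 | (2R,5S,6R)-2-tert-butyl-6-(10-hydroxydecyl)-1,3-dioxaspiro[4.5]dec-7-en-4-one | OCCCCCCCCCC[C@@H]1C=CCC[C@]12O[C@@H](C(C)(C)C)OC2=O | intermediate
14 | (R)-malic acid | O=C(O)C[C@@H](O)C(=O)O | starting material
15 | (3R)-2,5-dioxooxolan-3-yl trifluoroacetate | O=C1C[C@@H](OC(=O)C(F)(F)F)C(=O)O1 | intermediate
16 | (3R)-4-({10-[(2R,5S,6R)-2-tert-butyl-4-oxo-1,3-dioxaspiro[4.5]dec-7-en-6-yl]decyl}oxy)-4-oxo-3-[(trifluoroacetyl)oxy]butanoic acid | O=C(O)C[C@@H](OC(=O)C(F)(F)F)C(=O)OCCCCCCCCCC[C@@H]1C=CCC[C@]12O[C@@H](C(C)(C)C)OC2=O | intermediate
17 | (3R)-4-({10-[(2R,5S,6R)-2-tert-butyl-4-oxo-1,3-dioxaspiro[4.5]dec-7-en-6-yl]decyl}oxy)-3-hydroxy-4-oxobutanoic acid | O=C(O)C[C@@H](O)C(=O)OCCCCCCCCCC[C@@H]1C=CCC[C@]12O[C@@H](C(C)(C)C)OC2=O | intermediate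
18 | secondary ozonide of 17 (C7 and C8 of the spiro ring bridged as a 1,2,4-trioxolane; mixture at the two ozonide carbons) | O=C(O)C[C@@H](O)C(=O)OCCCCCCCCCC[C@@H]1C3OOC(O3)CC[C@]12O[C@@H](C(C)(C)C)OC2=O | intermediate
19 | (3R)-4-({(11S)-11-[(2R,4S)-2-tert-butyl-5-oxo-4-(3-oxopropyl)-1,3-dioxolan-4-yl]-12-oxododecyl}oxy)-3-hydroxy-4-oxobutanoic acid | O=C(O)C[C@@H](O)C(=O)OCCCCCCCCCC[C@H](C=O)[C@]1(CCC=O)O[C@@H](C(C)(C)C)OC1=O | intermediate
20 | (3R)-4-({(11S)-11-carboxy-11-[(2R,4S)-2-tert-butyl-4-(2-carboxyethyl)-5-oxo-1,3-dioxolan-4-yl]undecyl}oxy)-3-hydroxy-4-oxobutanoic acid | O=C(O)C[C@@H](O)C(=O)OCCCCCCCCCC[C@H](C(=O)O)[C@]1(CCC(=O)O)O[C@@H](C(C)(C)C)OC1=O | intermediate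
21 | (2S)-2-[(1S)-1-carboxy-11-{[(2R)-3-carboxy-2-hydroxypropanoyl]oxy}undecyl]-2-hydroxypentanedioic acid | O=C(O)C[C@@H](O)C(=O)OCCCCCCCCCC[C@H](C(=O)O)[C@@](O)(CCC(=O)O)C(=O)O | intermediate
22 | (2S)-2-[(1S)-1-carboxy-11-{[(2R)-3-carboxy-2-hydroxypropanoyl]oxy}undecyl]-5-oxooxolane-2-carboxylic acid | O=C(O)C[C@@H](O)C(=O)OCCCCCCCCCC[C@H](C(=O)O)[C@]1(C(=O)O)CCC(=O)O1 | target

## Step count and least certain steps

Total step count: 12. Longest linear sequence: 8 steps (steps 1, 2, 3, 7, 8, 10, 11, 12 from 1; equally steps 4, 5, 6, 7, 8, 10, 11, 12 from 6).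

**Step 7 (key step).** Most likely to go wrong: a monoalkyl diene is a weak and weakly directing partner. The cycloaddition may be slower than radical polymerisation of the dienophile, and regio-, exo- or facial control may be incomplete, giving isomers that are hard to separate. The extruded gas may also degrade the acetal.

The fallback drops the cycloaddition and joins the two centres by a catalytic aldol addition. It sets out from iodide 3 and comes back at 22.
- Iodide 3 alkylates the lithium enolate of S-tert-butyl thioacetate (LiN(i-Pr)2, THF/DMPU) to give S-tert-butyl 12-[(tert-butyldimethylsilyl)oxy]dodecanethioate F1.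
- Enolisation and silylation (LiN(i-Pr)2, Me3SiCl, −78 °C) give the (Z)-ketene S,O-acetal F2.
- A syn-selective Mukaiyama aldol addition of F2 to commercial dimethyl 2-oxoglutarate, catalysed by Cu(OTf)2 with a tert-butyl-bis(oxazoline) ligand (divalent copper chelated by the keto ester; ligand antipode chosen for the (S) carbinol), should give the silylated adduct F3. Acidic work-up then gives the tertiary aldol F4.
- Saponification (LiOH, aqueous THF, 0 °C) gives the silyloxy triacid F5. TFA/H2O removes the silyl ether and closes the lactone to the hydroxy lactone diacid F6.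
- Acylation of the primary hydroxyl of F6 with anhydride 15 gives, through the O-trifluoroacetate F7, the target 22. The free acids should form only labile mixed anhydrides that revert on aqueous work-up.

**Step 3.** Most likely to go wrong: ring opening of the 3-sulfolenyl anion to a dienyl sulfinate, and over-alkylation, compete with the slow SN2 reaction of a long-chain iodide.

The fallback builds the diene by cross-coupling. It sets out from 3 and comes back at 11, which then enters step 7 as a preformed diene.
- Displacement with LiC≡CH·H2NCH2CH2NH2 in DMSO gives tert-butyl(dodec-11-yn-1-yloxy)dimethylsilane F8.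
- Hydroboration with pinacolborane (cat. Cp2Zr(H)Cl, Et3N) gives the (E)-alkenyl pinacol boronate F9.
- Suzuki coupling with vinyl bromide (Pd(PPh3)4, aqueous K3PO4, THF) gives 11.

**Step 11.** Most likely to go wrong: in the interval between reductive work-up and chlorite oxidation, the α-branched aldehyde may enolise (epimerisation at the methine, or β-elimination of the acetal oxygen) and the 1,6-dialdehyde may undergo intramolecular aldol condensation. Over-ozonation at the acetal C–H is a further risk.

The fallback cleaves the alkene directly to the diacid and moves the malate to the end. It sets out from 12 and comes back at 22.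
- RuCl3 (cat.)/NaIO4 in MeCN/CCl4/H2O is applied to 12, where no secondary alcohol is present and aldehydes are oxidised as they form. This gives the silyloxy diacid F10.
- TFA/H2O converts F10 into the hydroxy lactone diacid F6, which is acylated with 15 through F7 to 22 as described for step 7.

**Step 12.** Most likely to go wrong: if cleavage of the hindered neopentyl-type acylal is slow, hydrolysis or acyl migration of the malate ester competes in the aqueous acid.

The fallback replaces hydrolysis by anhydrous acetal exchange. It sets out from 20 and comes back at 21, which lactonises to 22. Propane-1,3-dithiol and BF3·OEt2 in CH2Cl2 at 0 °C transfer the pivalaldehyde unit to sulfur; with no water present, ester hydrolysis is excluded.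

## Further compounds

F1 | step 7 | S-tert-butyl 12-[(tert-butyldimethylsilyl)oxy]dodecanethioate | CC(C)(C)SC(=O)CCCCCCCCCCCO[Si](C)(C)C(C)(C)C
F2 | step 7 | tert-butyl{[(11Z)-12-(tert-butylsulfanyl)-12-[(trimethylsilyl)oxy]dodec-11-en-1-yl]oxy}dimethylsilane | CC(C)(C)S/C(O[Si](C)(C)C)=C\CCCCCCCCCCO[Si](C)(C)C(C)(C)C
F3 | step 7 | dimethyl (2S)-2-[(2S)-1-(tert-butylsulfanyl)-12-[(tert-butyldimethylsilyl)oxy]-1-oxododecan-2-yl]-2-[(trimethylsilyl)oxy]pentanedioate | CC(C)(C)[Si](C)(C)OCCCCCCCCCC[C@H](C(=O)SC(C)(C)C)[C@@](O[Si](C)(C)C)(CCC(=O)OC)C(=O)OC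
F4 | step 7 | dimethyl (2S)-2-[(2S)-1-(tert-butylsulfanyl)-12-[(tert-butyldimethylsilyl)oxy]-1-oxododecan-2-yl]-2-hydroxypentanedioate | CC(C)(C)[Si](C)(C)OCCCCCCCCCC[C@H](C(=O)SC(C)(C)C)[C@@](O)(CCC(=O)OC)C(=O)OC
F5 | step 7 | (2S)-2-[(1S)-1-carboxy-11-[(tert-butyldimethylsilyl)oxy]undecyl]-2-hydroxypentanedioic acid | CC(C)(C)[Si](C)(C)OCCCCCCCCCC[C@H](C(=O)O)[C@@](O)(CCC(=O)O)C(=O)O
F6 | step 7 | (2S)-2-[(1S)-1-carboxy-11-hydroxyundecyl]-5-oxooxolane-2-carboxylic acid | OCCCCCCCCCC[C@H](C(=O)O)[C@]1(C(=O)O)CCC(=O)O1
F7 | step 7 | (2S)-2-[(1S)-1-carboxy-11-{[(2R)-3-carboxy-2-[(trifluoroacetyl)oxy]propanoyl]oxy}undecyl]-5-oxooxolane-2-carboxylic acid | O=C(O)C[C@@H](OC(=O)C(F)(F)F)C(=O)OCCCCCCCCCC[C@H](C(=O)O)[C@]1(C(=O)O)CCC(=O)O1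
F8 | step 3 | tert-butyl(dodec-11-yn-1-yloxy)dimethylsilane | C#CCCCCCCCCCCO[Si](C)(C)C(C)(C)C
F9 | step 3 | tert-butyldimethyl{[(11E)-12-(4,4,5,5-tetramethyl-1,3,2-dioxaborolan-2-yl)dodec-11-en-1-yl]oxy}silane | CC(C)(C)[Si](C)(C)OCCCCCCCCCC/C=C/B1OC(C)(C)C(C)(C)O1
F10 | step 11 | (2S)-2-[(2R,4S)-2-tert-butyl-4-(2-carboxyethyl)-5-oxo-1,3-dioxolan-4-yl]-12-[(tert-butyldimethylsilyl)oxy]dodecanoic acid | CC(C)(C)[Si](C)(C)OCCCCCCCCCC[C@H](C(=O)O)[C@]1(CCC(=O)O)O[C@@H](C(C)(C)C)OC1=O
F0 | step 12 | none | none
A1 | alternative 1 | dimethyl (2S)-2-[(2S)-12-[(tert-butyldimethylsilyl)oxy]-1-methoxy-1-oxododecan-2-yl]-2-hydroxypentanedioate | CC(C)(C)[Si](C)(C)OCCCCCCCCCC[C@H](C(=O)OC)[C@@](O)(CCC(=O)OC)C(=O)OC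
A2 | alternative 2 | methyl 5-[(triisopropylsilyl)oxy]furan-2-carboxylate | COC(=O)c1ccc(O[Si](C(C)C)(C(C)C)C(C)C)o1
A3 | alternative 2 | methyl (2S)-2-[(2S)-1-ethoxy-1,4-dioxobutan-2-yl]-5-oxo-2,5-dihydrofuran-2-carboxylate | O=CC[C@H](C(=O)OCC)[C@]1(C(=O)OC)C=CC(=O)O1
A4 | alternative 3 | diethyl (2S,3R)-3-{10-[(tert-butyldimethylsilyl)oxy]decyl}-2-hydroxybutanedioate | CCOC(=O)[C@H](CCCCCCCCCCO[Si](C)(C)C(C)(C)C)[C@H](O)C(=O)OCC
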